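The target is a cis-fused ketal that is expected to be a kinetic isomer of its ring-opened 3-aryl flavone, so it is reached from that flavone without equilibration. The route rests on the aryl ether bond O1–C8a between ring A and the pyranone ring C: a 2-aryl-1,3-diketone bearing a 2,4,6-trifluorophenyl ring closes ring C by enolate O-arylation. Because C3 carries the doubly ortho-oxygenated flavan benzo ring D, the closure freezes the C3–C8'' bond as a stereogenic axis, set by a chiral cation. This axis later steers O7'' onto one face of C2 of the derived flavylium ion and so fixes C2 and C3; C2'' comes from asymmetric transfer hydrogenation.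

Key step: step 9

Numbering: upper unit O1, C2 (ketal carbon), C3, C4 (carbonyl), C4a, C5–C8, C8a (ring A; ring C = pyranone; ring B = aryl on C2); flavan unit with double primes, C2'', C4a''–C8a'' (ring D), its pyran = ring E, its aryl = ring F.

Assumption: the C3–C8'' bond of the 3-aryl chromones 15, 17 and 18 (four ortho substituents) is taken to rotate only on strong heating; SMILES has no symbol for such an axis, so its sense (aS) is carried by the names [seen from the face showing C2 left, C4 right and ring D on top, O7'' points to the viewer].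

Step 1
Reactants: 1 2,4,6-trihydroxybenzaldehyde; 2 chloromethyl methyl ether
Product: 3 2,6-dihydroxy-4-(methoxymethoxy)benzaldehyde
Conditions: MOMCl (1.0 equiv), iPr2NEt, CH2Cl2, 0 °C
Reagents that add atoms: chloromethyl methyl ether (2), COCCl
Why: Williamson-type O-alkylation; the 4-OH is the most acidic hydroxyl and the only one not hydrogen-bonded to the formyl oxygen, so one equivalent of MOMCl should alkylate it selectively.

Step 2
Reactants: 3 2,6-dihydroxy-4-(methoxymethoxy)benzaldehyde; 4 benzyl bromide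
Product: 5 2-(benzyloxy)-6-hydroxy-4-(methoxymethoxy)benzaldehyde
Conditions: BnBr (1.0 equiv), K2CO3, acetone, 50 °C
Reagents that add atoms: benzyl bromide (4), BrCc1ccccc1
Why: Williamson etherification of one of two equivalent chelated hydroxyls; the second, still hydrogen-bonded to C=O, reacts much more slowly, so the reaction should stop at the mono-ether.

Step 3
Reactants: 5 2-(benzyloxy)-6-hydroxy-4-(methoxymethoxy)benzaldehyde; 6 1-[4-(benzyloxy)phenyl]ethan-1-one
Product: 7 (E)-3-[2-(benzyloxy)-6-hydroxy-4-(methoxymethoxy)phenyl]-1-[4-(benzyloxy)phenyl]prop-2-en-1-one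
Conditions: KOH, EtOH, 40 °C
Reagents that add atoms: 1-[4-(benzyloxy)phenyl]ethan-1-one (6), CC(=O)c1ccc(OCc2ccccc2)cc1
Why: Claisen–Schmidt aldol condensation of the methyl ketone enolate with the aldehyde, with E1cB dehydration giving the E-enone.

Step 4
Reactants: 7 (E)-3-[2-(benzyloxy)-6-hydroxy-4-(methoxymethoxy)phenyl]-1-[4-(benzyloxy)phenyl]prop-2-en-1-one
Product: 8 (1S)-3-[2-(benzyloxy)-6-hydroxy-4-(methoxymethoxy)phenyl]-1-[4-(benzyloxy)phenyl]propan-1-ol
Conditions: RuCl[(S,S)-TsDPEN](p-cymene) (2 mol %), HCO2H–Et3N (5:2), EtOAc, 40 °C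
Reagents that add atoms: none
Why: Asymmetric transfer hydrogenation; the ruthenium hydride should first reduce the enone C=C in the conjugate sense and then the aryl ketone through the six-membered metal–ligand bifunctional transition state, the (S,S) ligand giving the (S)-carbinol that becomes C2''.

Step 5
Reactants: 8 (1S)-3-[2-(benzyloxy)-6-hydroxy-4-(methoxymethoxy)phenyl]-1-[4-(benzyloxy)phenyl]propan-1-ol
Product: 9 (2R)-5-(benzyloxy)-2-[4-(benzyloxy)phenyl]-7-(methoxymethoxy)chromane
Conditions: PPh3, DIAD, THF, 0 °C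
Reagents that add atoms: none
Why: Intramolecular Mitsunobu etherification (6-exo-tet); the phenol displaces the activated benzylic oxygen with inversion, turning the (S)-alcohol into the (2R)-chromane, and the low temperature limits ionisation of the p-alkoxybenzylic centre.

Step 6
Reactants: 9 (2R)-5-(benzyloxy)-2-[4-(benzyloxy)phenyl]-7-(methoxymethoxy)chromane; 10 N-bromosuccinimide
Product: 11 (2R)-5-(benzyloxy)-2-[4-(benzyloxy)phenyl]-8-bromo-7-(methoxymethoxy)chromane
Conditions: NBS (1.0 equiv), CH2Cl2, −78 to 0 °C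
Reagents that add atoms: N-bromosuccinimide (10), O=C1CCC(=O)N1Br
Why: Electrophilic aromatic bromination of the phloroglucinol-type ring D at C8, which lies between the ring oxygen and OMOM and is less hindered than C6 between two acyclic ethers.

Step 7
Reactants: 11 (2R)-5-(benzyloxy)-2-[4-(benzyloxy)phenyl]-8-bromo-7-(methoxymethoxy)chromane; 6 1-[4-(benzyloxy)phenyl]ethan-1-one
Product: 12 1-[4-(benzyloxy)phenyl]-2-[(2R)-5-(benzyloxy)-2-[4-(benzyloxy)phenyl]-7-(methoxymethoxy)chroman-8-yl]ethan-1-one
Conditions: Pd2(dba)3 (2.5 mol %), XPhos, NaOtBu, toluene, 80 °C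
Reagents that add atoms: 1-[4-(benzyloxy)phenyl]ethan-1-one (6), CC(=O)c1ccc(OCc2ccccc2)cc1
Why: Palladium-catalysed ketone α-arylation (Buchwald–Hartwig type) by oxidative addition, enolate binding and C–C reductive elimination; the bulky biaryl phosphine serves the di-ortho-substituted bromide and the hindered product should resist a second arylation.

Step 8
Reactants: 12 1-[4-(benzyloxy)phenyl]-2-[(2R)-5-(benzyloxy)-2-[4-(benzyloxy)phenyl]-7-(methoxymethoxy)chroman-8-yl]ethan-1-one; 13 2,4,6-trifluorobenzoyl chloride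
Product: 14 1-[4-(benzyloxy)phenyl]-2-[(2R)-5-(benzyloxy)-2-[4-(benzyloxy)phenyl]-7-(methoxymethoxy)chroman-8-yl]-3-(2,4,6-trifluorophenyl)propane-1,3-dione
Conditions: LiN(SiMe3)2 (2.2 equiv), THF, −78 °C; 13; AcOH quench, −40 °C
Reagents that add atoms: 2,4,6-trifluorobenzoyl chloride (13), O=C(Cl)c1c(F)cc(F)cc1F
Why: Claisen-type C-acylation of the ketone enolate; the second equivalent of base removes the acidic methine so any O-acylated material is funnelled to the diketonate, and the cold acidic quench should keep the fluorinated ring from closing prematurely.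

Step 9
Reactants: 14 1-[4-(benzyloxy)phenyl]-2-[(2R)-5-(benzyloxy)-2-[4-(benzyloxy)phenyl]-7-(methoxymethoxy)chroman-8-yl]-3-(2,4,6-trifluorophenyl)propane-1,3-dione
Product: 15 (aS)-2-[4-(benzyloxy)phenyl]-3-[(2R)-5-(benzyloxy)-2-[4-(benzyloxy)phenyl]-7-(methoxymethoxy)chroman-8-yl]-5,7-difluoro-4H-chromen-4-one
Conditions: N-[3,5-bis(trifluoromethyl)benzyl]cinchoninium or -cinchonidinium bromide (10 mol %; using the pseudo-enantiomer that gives 15, chosen by screening), solid K3PO4, toluene, 0 °C
Reagents that add atoms: none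
Why: Proposed new method: the diketone enolate, ion-paired with a chiral quaternary ammonium cation, attacks an ortho C–F carbon of the trifluorobenzoyl ring through the oxygen on C2 (addition–elimination via a Meisenheimer anion, loss of fluoride); the closest known reactions are the base-mediated SNAr closure of 2-fluorobenzoyl 1,3-diketones to chromones and the cation-directed O-alkylation of α-aryl enolates that gives atropisomers by dynamic kinetic resolution. Ring C closes in a 6-exo-trig sense at C8a by forming O1–C8a; C-attack would need a four-membered ring and the para fluorine cannot be reached, so only this ring can form. No sp3 centre is created; the new stereo-element is the C3–C8'' axis, which rotates freely in the enolate and is frozen as the ring closes. The two rotamers therefore pass through diastereomeric ion-paired transition states, and the cation, not the remote C2'' centre, is expected to decide the sense. The step needs atroposelectivity and suppression of the achiral background reaction, which the insoluble potassium enolate in toluene should secure; the two equivalent ortho fluorines remove any regiochemical question. The fluorines left at C5 and C7 activate the ring enough for closure at 0 °C, below the rotation threshold of the product.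

Step 10
Reactants: 15 (aS)-2-[4-(benzyloxy)phenyl]-3-[(2R)-5-(benzyloxy)-2-[4-(benzyloxy)phenyl]-7-(methoxymethoxy)chroman-8-yl]-5,7-difluoro-4H-chromen-4-one; 16 benzyl alcohol
Product: 17 (aS)-5,7-bis(benzyloxy)-2-[4-(benzyloxy)phenyl]-3-[(2R)-5-(benzyloxy)-2-[4-(benzyloxy)phenyl]-7-(methoxymethoxy)chroman-8-yl]-4H-chromen-4-one
Conditions: BnOH (2.2 equiv), NaH, DMF, 0 to 20 °C
Reagents that add atoms: benzyl alcohol (16), OCc1ccccc1
Why: Twofold nucleophilic aromatic substitution by benzyl oxide at C7 (para to the C4 carbonyl) and C5 (ortho to it), both activated by the pyranone carbonyl; room temperature should leave the axis intact.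

Step 11
Reactants: 17 (aS)-5,7-bis(benzyloxy)-2-[4-(benzyloxy)phenyl]-3-[(2R)-5-(benzyloxy)-2-[4-(benzyloxy)phenyl]-7-(methoxymethoxy)chroman-8-yl]-4H-chromen-4-one
Product: 18 (aS)-5,7-bis(benzyloxy)-2-[4-(benzyloxy)phenyl]-3-[(2R)-5-(benzyloxy)-2-[4-(benzyloxy)phenyl]-7-hydroxychroman-8-yl]-4H-chromen-4-one
Conditions: ZnBr2, n-PrSH, CH2Cl2, 0 °C
Reagents that add atoms: none
Why: Lewis acid–thiol cleavage of the MOM acetal (ZnBr2 activates the acetal, the thiol captures the methoxymethyl cation) under cold aprotic conditions that should leave benzyl ethers, the chromone and the axis untouched.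

Step 12
Reactants: 18 (aS)-5,7-bis(benzyloxy)-2-[4-(benzyloxy)phenyl]-3-[(2R)-5-(benzyloxy)-2-[4-(benzyloxy)phenyl]-7-hydroxychroman-8-yl]-4H-chromen-4-one
Product: 21 (2S,3S,2''R)-penta-O-benzyl ether of the target, via 4-silyloxyflavylium triflate 19 (not isolated), via silyl enol ether ketal 20 (not isolated)
Conditions: Me3SiOSO2CF3 (1.05 equiv), CH2Cl2, −78 °C; 2,6-di-tert-butylpyridine; then Bu4NF–AcOH (1:1), −78 to −20 °C
Reagents that add atoms: none
Why: O-silylation of the pyranone carbonyl gives a flavylium ion whose C2 is captured 5-exo by the neighbouring phenol O7'' on the face fixed by the (aS) axis (the flavylium-to-ketal chemistry of A-type proanthocyanidins), setting C2 as S, and buffered fluoride then frees the enol, which can ketonise only to the cis ring fusion, setting C3 as S, so the ketal is trapped kinetically and never exposed to equilibrating acid or base.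

Step 13
Reactants: 21 (2S,3S,2''R)-penta-O-benzyl ether of the target
Product: 22 target CNP0179743.1
Conditions: H2 (1 atm), Pd/C, EtOAc–MeOH, 20 °C
Reagents that add atoms: none
Why: Neutral hydrogenolysis of the five benzyl ethers; without acid or base the ketal and the C3–H centre should not open, and the aryl ketone, a vinylogous ester, should resist reduction.

Compound list
1 | 2,4,6-trihydroxybenzaldehyde | O=Cc1c(O)cc(O)cc1O | starting material
2 | chloromethyl methyl ether | COCCl | starting material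
3 | 2,6-dihydroxy-4-(methoxymethoxy)benzaldehyde | COCOc1cc(O)c(C=O)c(O)c1 | intermediate
4 | benzyl bromide | BrCc1ccccc1 | starting material
5 | 2-(benzyloxy)-6-hydroxy-4-(methoxymethoxy)benzaldehyde | COCOc1cc(O)c(C=O)c(OCc2ccccc2)c1 | intermediate
6 | 1-[4-(benzyloxy)phenyl]ethan-1-one | CC(=O)c1ccc(OCc2ccccc2)cc1 | starting material
7 | (E)-3-[2-(benzyloxy)-6-hydroxy-4-(methoxymethoxy)phenyl]-1-[4-(benzyloxy)phenyl]prop-2-en-1-one | O=C(/C=C/c1c(O)cc(OCOC)cc1OCc1ccccc1)c1ccc(OCc2ccccc2)cc1 | intermediate
8 | (1S)-3-[2-(benzyloxy)-6-hydroxy-4-(methoxymethoxy)phenyl]-1-[4-(benzyloxy)phenyl]propan-1-ol | O[C@@H](CCc1c(O)cc(OCOC)cc1OCc1ccccc1)c1ccc(OCc2ccccc2)cc1 | intermediate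
9 | (2R)-5-(benzyloxy)-2-[4-(benzyloxy)phenyl]-7-(methoxymethoxy)chromane | COCOc1cc(OCc2ccccc2)c2c(c1)O[C@@H](c1ccc(OCc3ccccc3)cc1)CC2 | intermediate
10 | N-bromosuccinimide | O=C1CCC(=O)N1Br | starting material
11 | (2R)-5-(benzyloxy)-2-[4-(benzyloxy)phenyl]-8-bromo-7-(methoxymethoxy)chromane | COCOc1cc(OCc2ccccc2)c2c(c1Br)O[C@@H](c1ccc(OCc3ccccc3)cc1)CC2 | intermediate
12 | 1-[4-(benzyloxy)phenyl]-2-[(2R)-5-(benzyloxy)-2-[4-(benzyloxy)phenyl]-7-(methoxymethoxy)chroman-8-yl]ethan-1-one | COCOc1cc(OCc2ccccc2)c2c(c1CC(=O)c1ccc(OCc3ccccc3)cc1)O[C@@H](c1ccc(OCc3ccccc3)cc1)CC2 | intermediate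
13 | 2,4,6-trifluorobenzoyl chloride | O=C(Cl)c1c(F)cc(F)cc1F | starting material
14 | 1-[4-(benzyloxy)phenyl]-2-[(2R)-5-(benzyloxy)-2-[4-(benzyloxy)phenyl]-7-(methoxymethoxy)chroman-8-yl]-3-(2,4,6-trifluorophenyl)propane-1,3-dione (enolisable; central carbon not defined) | COCOc1cc(OCc2ccccc2)c2c(c1C(C(=O)c1ccc(OCc3ccccc3)cc1)C(=O)c1c(F)cc(F)cc1F)O[C@@H](c1ccc(OCc3ccccc3)cc1)CC2 | intermediate
15 | (aS)-2-[4-(benzyloxy)phenyl]-3-[(2R)-5-(benzyloxy)-2-[4-(benzyloxy)phenyl]-7-(methoxymethoxy)chroman-8-yl]-5,7-difluoro-4H-chromen-4-one | COCOc1cc(OCc2ccccc2)c2c(c1-c1c(-c3ccc(OCc4ccccc4)cc3)oc3cc(F)cc(F)c3c1=O)O[C@@H](c1ccc(OCc3ccccc3)cc1)CC2 | intermediate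
16 | benzyl alcohol | OCc1ccccc1 | starting material
17 | (aS)-5,7-bis(benzyloxy)-2-[4-(benzyloxy)phenyl]-3-[(2R)-5-(benzyloxy)-2-[4-(benzyloxy)phenyl]-7-(methoxymethoxy)chroman-8-yl]-4H-chromen-4-one | COCOc1cc(OCc2ccccc2)c2c(c1-c1c(-c3ccc(OCc4ccccc4)cc3)oc3cc(OCc4ccccc4)cc(OCc4ccccc4)c3c1=O)O[C@@H](c1ccc(OCc3ccccc3)cc1)CC2 | intermediate
18 | (aS)-5,7-bis(benzyloxy)-2-[4-(benzyloxy)phenyl]-3-[(2R)-5-(benzyloxy)-2-[4-(benzyloxy)phenyl]-7-hydroxychroman-8-yl]-4H-chromen-4-one | Oc1cc(OCc2ccccc2)c2c(c1-c1c(-c3ccc(OCc4ccccc4)cc3)oc3cc(OCc4ccccc4)cc(OCc4ccccc4)c3c1=O)O[C@@H](c1ccc(OCc3ccccc3)cc1)CC2 | intermediate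
19 | (aS)-4-(trimethylsilyloxy)flavylium trifluoromethanesulfonate derived from 18 (not isolated) | Oc1cc(OCc2ccccc2)c2c(c1-c1c(-c3ccc(OCc4ccccc4)cc3)[o+]c3cc(OCc4ccccc4)cc(OCc4ccccc4)c3c1O[Si](C)(C)C)O[C@@H](c1ccc(OCc3ccccc3)cc1)CC2.[O-]S(=O)(=O)C(F)(F)F | intermediate
20 | cis-ketal with C3=C4 trimethylsilyl enol ether, ketal carbon configured as in 21, C2'' (R) (not isolated) | C[Si](C)(C)OC1c2c(OCc5ccccc5)cc(OCc5ccccc5)cc2O[C@@]2(c3ccc(OCc5ccccc5)cc3)Oc3cc(OCc5ccccc5)c4c(c3C=12)O[C@@H](c1ccc(OCc5ccccc5)cc1)CC4 | intermediate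
21 | (2S,3S,2''R)-penta-O-benzyl ether of the target (benzyl on O5, O7, O4' of ring B, O5'' and O4 of ring F) | O=C1c2c(OCc5ccccc5)cc(OCc5ccccc5)cc2O[C@@]2(c3ccc(OCc5ccccc5)cc3)Oc3cc(OCc5ccccc5)c4c(c3[C@@H]12)O[C@@H](c1ccc(OCc5ccccc5)cc1)CC4 | intermediate
22 | target CNP0179743.1: cis-fused furo-chromanone ketal, C2 (S), C3 (S), C2'' (R), five free phenols | O=C1c2c(O)cc(O)cc2O[C@@]2(c3ccc(O)cc3)Oc3cc(O)c4c(c3[C@@H]12)O[C@@H](c1ccc(O)cc1)CC4 | target

Total step count: 13. Longest linear sequence: 13 steps (1 to 22).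

Steps most likely to fail

Step 9 (Proposed new method). The chiral cation may discriminate poorly between the two enolate rotamers (low atroposelectivity), or the achiral potassium enolate may close the ring in the background. Fallback, known chemistry with stereocontrol moved to a separation and recycling loop: from 14, ring closure with K2CO3 in DMF at 20 °C, an established chromone synthesis, should give 15 together with its (aR)-atropisomer F1. Because C2'' is present the two are diastereomers and are separated on silica. F1 is re-equilibrated by heating in o-dichlorobenzene at about 150 °C and separated again; the route continues from 15.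

Step 12. The phenol may be silylated instead of the carbonyl oxygen, or the ketal may re-ionise to the flavylium ion and collapse to the flavone during desilylation. Fallback through a lower oxidation level, where ketal formation is downhill: from 18, LiAlH4 in THF at 0 °C reduces C4=O to the 4H-chromen-4-ol F2. A trace of camphorsulfonic acid in CH2Cl2 at −40 °C ionises F2 to the 4-unsubstituted flavylium ion, which O7'' captures at C2; an Et3N quench gives the 2H-chromene ketal F3. Hydroboration with BH3·THF and NaBO3·4H2O work-up places H on C3 and OH on C4, giving the C4 alcohol F4. Dess–Martin periodinane with NaHCO3 then oxidises F4 to 21.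

Step 7. Oxidative addition and reductive elimination at the doubly ortho-oxygenated bromide may be slow, leading to protodebromination and self-condensation of the ketone. Fallback with reversed polarity: from 11, n-BuLi in THF at −78 °C and then ZnCl2 give the arylzinc chloride F5. Nickel-catalysed Negishi coupling of F5 with commercial 2-bromo-1-[4-(benzyloxy)phenyl]ethan-1-one (NiCl2(dme), 2,2'-bipyridine, THF, −30 °C) should deliver 12.

Further compounds
F1 | step 9 | (aR)-atropisomer of 15 (same constitution, opposite sense of the C3–C8'' axis) | COCOc1cc(OCc2ccccc2)c2c(c1-c1c(-c3ccc(OCc4ccccc4)cc3)oc3cc(F)cc(F)c3c1=O)O[C@@H](c1ccc(OCc3ccccc3)cc1)CC2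
F2 | step 12 | (aS)-5,7-bis(benzyloxy)-2-[4-(benzyloxy)phenyl]-3-[(2R)-5-(benzyloxy)-2-[4-(benzyloxy)phenyl]-7-hydroxychroman-8-yl]-4H-chromen-4-ol (C4 epimers) | Oc1cc(OCc2ccccc2)c2c(c1C1=C(c3ccc(OCc4ccccc4)cc3)Oc3cc(OCc4ccccc4)cc(OCc4ccccc4)c3C1O)O[C@@H](c1ccc(OCc3ccccc3)cc1)CC2
F3 | step 12 | 2H-chromene ketal (C3=C4, H on C4), ketal carbon configured as in 21 | C1c2c(OCc5ccccc5)cc(OCc5ccccc5)cc2O[C@@]2(c3ccc(OCc5ccccc5)cc3)Oc3cc(OCc5ccccc5)c4c(c3C=12)O[C@@H](c1ccc(OCc5ccccc5)cc1)CC4
F4 | step 12 | C4 alcohol of 21 (C4 configuration from syn-hydroboration, not carried forward) | OC1c2c(OCc5ccccc5)cc(OCc5ccccc5)cc2O[C@@]2(c3ccc(OCc5ccccc5)cc3)Oc3cc(OCc5ccccc5)c4c(c3[C@@H]12)O[C@@H](c1ccc(OCc5ccccc5)cc1)CC4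
F5 | step 7 | [(2R)-5-(benzyloxy)-2-[4-(benzyloxy)phenyl]-7-(methoxymethoxy)chroman-8-yl]zinc chloride | COCOc1cc(OCc2ccccc2)c2c(c1[Zn]Cl)O[C@@H](c1ccc(OCc3ccccc3)cc1)CC2
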